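## Analysis of the target

The target 26 is an eremophilane, a cis-fused decalin. Ring A is C1–C5 plus C10 and ring B is C5–C10. C5 carries a quaternary methyl (C14), C4 a methyl (C15), C7 an isopropenyl group (C11–C13), C8 a ketone, and C3 and C9 carry angelate esters. These carbon numbers are used for every intermediate, and β means the face of C14.

The six stereocentres are 3R,4R,5R,7R,9R,10S. C15, H-10, the C9 oxygen and the C7 isopropenyl group are β like C14; the C3 oxygen is α, trans to C15.

In the chair–chair conformer with C14 equatorial on ring B, the C7 and C9 substituents are both equatorial. The two centres α to the ketone therefore sit in their stable configurations, whereas C4, C5 and C10 cannot be corrected once set.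

The sensitive groups are the angelates (Z to E drift to tiglates), the β,γ-unsaturated isopropenyl ketone (it can slip into conjugation as a C7=C11 enone) and the base-labile α-acyloxy ketone.

The hard parts are the vicinal cis methyls at C4/C5 with C5 quaternary at the ring fusion, the cis fusion itself, and three contiguous functionalised carbons C7–C8–C9.

The strategy rests on ring B. The C7 isopropenyl group beside the C8 carbonyl is read as an acetyl group beside an oxygenated carbon. C6–C7 with its three-carbon branch is then methyl vinyl ketone, and C5, C10, C9, C8 are a 1-oxygenated diene attached to ring A.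

## Retrosynthetic reasoning

**Ester C–O bonds.** The two angelates are cut last, giving diol 23 and angelic acid 24. The angelate is the most fragile element and should meet no further reagent. The forward step must transfer the Z acyl group to two secondary hydroxyls, one an α-ketol, without geometric leakage.

**C9–O bond.** Diol 23 comes from the silyl-protected ketol 22, and 22 from oxidation of silyl enol ether 20 through epoxide 21. Oxygen is introduced at C9 late because an enol ether fixed at C8=C9 is exactly what conjugate reduction of a 9-en-8-one delivers. The forward step must oxidise the enol ether on the β face and spare the isopropenyl alkene.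

**C10–H bond.** Enol ether 20 is traced to enone 19 by conjugate hydride delivery with silyl trapping. One operation sets the ring fusion and fixes the enolate regiochemistry; the hydride has to arrive on the C14 face.

**C7–H bond.** Enone 19 is the C7 epimer of enone 17, reached through dienolate 18. The cycloaddition places the three-carbon branch α, and α is also the stable position in the enone (equatorial, away from the axial C14). The inversion is put at the enone stage for three reasons:
- The axial C14 screens the β face of the planar C7, so a kinetic proton must come from α.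
- After C10 is reduced, the 7β isomer becomes the all-equatorial one and is thermodynamically secure.
- Done after the reduction, the same protonation would have to enter the concave face of a cis-decalin.

**Adjustments back to the cycloadduct.** Enone 17 comes from allylic alcohol 16, 16 from silyl ether 15, and 15 from methyl ketone 14 by methylenation (C11=C12). The acetyl group is kept through the cycloaddition because it activates the dienophile. Methylenation precedes release of the C8 hydroxyl so that a β-hydroxy ketone prone to retro-aldol cleavage never appears.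

**Key disconnection, C5–C6 and C7–C8.** Adduct 14 is cut to diene 12 and methyl vinyl ketone 13. These two bonds close ring B onto a ring A that already holds C3 and C4, create the quaternary C5, put oxygen on C8 and leave the C9=C10 alkene needed for the enone chemistry. The forward step must bond C5, the vinylogous donor terminus, to the enone β-carbon on the face opposite C15. The C7 and C8 configurations formed here are not carried to the target.

**C9–C10 bond.** Diene 12 comes from aldehyde 11, 11 from acetal 10, and 10 from enol triflate 8 and zinc reagent 9. A masked two-carbon aldehyde is coupled to a hindered tetrasubstituted triflate and unmasked without moving the ring alkene into conjugation.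

**C4–C15 bond.** Triflate 8 comes from enone 6 through enolate 7. Conjugate methyl addition anti to the C3 silyloxy group sets C4, and trapping the enolate fixes the C5=C10 alkene regiospecifically.

**C5–C14 bond and C3.** Enone 6 comes from iodoenone 5 and 5 from enone 4 (α-iodination, methyl cross-coupling). Enone 4 comes from ketal 3, alcohol 2 and enone 1. A catalytic enantioselective reduction of 1 sets C3, and hydrolysis of the masked second ketone turns the carbinol into the γ-oxygen of the enone. This avoids an allylic oxidation of uncertain regiochemistry and a resolution that discards half the material.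

## Alternatives that were turned down

**Alternative 1:** The cut is at C9–C10 and C5–C14 on ring A, with no ring formed. In the forward step a copper-catalysed asymmetric conjugate vinylation of enone A2 at C10 is followed by C-methylation of the enolate at C5, giving ketone A1 with vinyl cis to the butenyl chain; ring B would be closed later by metathesis at C8=C9.
- For: a catalyst sets the absolute configuration, and C5 and C10 with the cis relationship arise in one flask from trivial materials. On this point it is stronger than the chosen route, which relies on substrate control at C5 and a later hydride delivery at C10.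
- Against: α-substituted cyclohexenones are poor substrates for asymmetric conjugate vinylation. A1 has none of the peripheral functionality: C4 is a ketone that must become the β-methyl carbon beside a quaternary centre, C3 needs oxygen, C7 is an unactivated methylene that must receive the isopropenyl group, and the C8=C9 alkene must become a regiodefined α-acyloxy ketone.
- Comparison: four new stereocontrol problems and well over ten further steps follow its key step. The chosen cycloaddition delivers ring B with the C7 branch, the C8 oxygen and the C9=C10 alkene in place, on a ring A whose C3 and C4 are already set.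

**Alternative 2:** The cut is at C5–C10 and C6–C7, closing both rings. Heating trienone A4 would bring its methacryloyl alkene onto the (Z)-2-silyloxydiene and give octalin A3.
- For: it is the most bond-forming option (two rings, the quaternary centre and the ring fusion in one step). Its enol silyl ether emerges at C8=C9, as well placed for C9 oxygenation as in the chosen route.
- Against: a Z diene whose tether is the cis substituent reacts reluctantly and competes with 1,5-hydrogen shift at the temperatures needed. Facial control rests on a single epimerisable centre α to the C4 ketone. A3 lacks C15 (a ketone flanked by a quaternary carbon and an alkoxy carbon must become a β-methyl group) and lacks the C7 isopropenyl group.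
- Comparison: it wins on convergence of ring construction. The chosen route offers instead a skeleton that is complete after the key step, with C15 set beforehand by a reliable anti cuprate addition.

**Alternative 3:** The cut is at C9–C10. A Lewis acid would make C10 of the ring A allylsilane in aldehyde A6 attack the C9 aldehyde anti to silicon (intramolecular Hosomi–Sakurai reaction), giving carbinol A5 with the alkene moved to C1–C2.
- For: the cis fusion is stereospecific through the anti SE2' course, and C8 and C9 arrive oxygenated and differentiated without a late enolate oxidation. On C10 and C9 control it is stronger than the chosen route.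
- Against: A6 needs four contiguous ring A stereocentres (including the quaternary C5 and the silyl-bearing C2) plus a chain stereocentre at C8, all built linearly before the key step. The C9 configuration depends on a synclinal versus antiperiplanar transition state. A5 has a C1=C2 alkene to saturate and again an unfunctionalised C7.
- Comparison: the chosen route reaches its precursor in nine steps from a purchased enone and carries the C7 branch through the key step.

Key step: step 10

## Route

Remark on the chemistry: compounds 1, 9, 13 and 24 are taken as purchased; C14 and C15 are β in every bicyclic compound.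

Step 1
Reactants: 1 1,4-dioxaspiro[4.5]dec-6-en-8-one
Product: 2 (R)-1,4-dioxaspiro[4.5]dec-6-en-8-ol
Conditions: (S)-2-methyl-CBS-oxazaborolidine (10 mol %), BH3·SMe2, THF, −30 °C; MeOH, then aq. work-up
Reagents that add atoms: none
Why: CBS reduction; the oxazaborolidine–borane complex binds the carbonyl with the alkenyl arm as the large group and delivers hydride within the complex, so the S catalyst should give the R carbinol, which becomes C3. Low temperature favours 1,2-reduction over hydroboration.

Step 2
Reactants: 2 (R)-1,4-dioxaspiro[4.5]dec-6-en-8-ol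
Product: 3 (R)-8-(triisopropylsilyloxy)-1,4-dioxaspiro[4.5]dec-6-ene
Conditions: TIPSOTf, 2,6-lutidine, CH2Cl2, 0 °C
Reagents that add atoms: triisopropylsilyl trifluoromethanesulfonate, CC(C)[Si](OS(=O)(=O)C(F)(F)F)(C(C)C)C(C)C
Why: Standard silylation of a secondary allylic alcohol; the bulky TIPS ether is chosen to direct the later cuprate addition and to outlast the TBS ether at C8.

Step 3
Reactants: 3 (R)-8-(triisopropylsilyloxy)-1,4-dioxaspiro[4.5]dec-6-ene
Product: 4 (R)-4-(triisopropylsilyloxy)cyclohex-2-en-1-one
Conditions: PPTS, acetone/H2O, 55 °C
Reagents that add atoms: water, O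
Why: Acid-catalysed hydrolysis of an allylic ketal; the secondary TIPS ether tolerates the pyridinium acid and the carbinol carbon is not touched, so it becomes the γ-oxygenated centre of the enone.

Step 4
Reactants: 4 (R)-4-(triisopropylsilyloxy)cyclohex-2-en-1-one
Product: 5 (R)-2-iodo-4-(triisopropylsilyloxy)cyclohex-2-en-1-one
Conditions: I2, pyridine, CH2Cl2, 0 °C → rt
Reagents that add atoms: iodine, II
Why: α-Iodination of an enone by reversible conjugate addition of pyridine, iodination of the enolate and elimination; no stereocentre is involved.

Step 5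
Reactants: 5 (R)-2-iodo-4-(triisopropylsilyloxy)cyclohex-2-en-1-one
Product: 6 (R)-2-methyl-4-(triisopropylsilyloxy)cyclohex-2-en-1-one
Conditions: Me2Zn, PdCl2(dppf) (5 mol %), THF, 0 °C → rt
Reagents that add atoms: dimethylzinc, C[Zn]C
Why: Negishi coupling of an α-iodoenone; the neutral medium avoids β-elimination of the γ-silyloxy group, and the methyl introduced is C14.

Step 6
Reactants: 6 (R)-2-methyl-4-(triisopropylsilyloxy)cyclohex-2-en-1-one
Product: 8 (3R,4R)-2,3-dimethyl-4-(triisopropylsilyloxy)cyclohex-1-en-1-yl trifluoromethanesulfonate, via lithium enolate 7 (not isolated)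
Conditions: Me2CuLi (from MeLi, CuI), Et2O, −78 → −40 °C; then PhNTf2, THF, −40 °C → rt
Reagents that add atoms: lithium dimethylcuprate, [Li+].C[Cu-]C; N-phenylbis(trifluoromethanesulfonimide), O=S(=O)(N(c1ccccc1)S(=O)(=O)C(F)(F)F)C(F)(F)F
Why: Cuprate conjugate addition occurs anti to the bulky γ-silyloxy group and sets C4 with C15 trans to oxygen. The regiodefined enolate 7 is O-sulfonylated before it can equilibrate, which fixes the tetrasubstituted C5=C10 enol triflate.

Step 7
Reactants: 8 (3R,4R)-2,3-dimethyl-4-(triisopropylsilyloxy)cyclohex-1-en-1-yl trifluoromethanesulfonate; 9 (1,3-dioxolan-2-ylmethyl)zinc bromide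
Product: 10 2-{[(3R,4R)-2,3-dimethyl-4-(triisopropylsilyloxy)cyclohex-1-en-1-yl]methyl}-1,3-dioxolane
Conditions: Pd(OAc)2 (5 mol %), SPhos (10 mol %), LiCl, THF, 50 °C
Reagents that add atoms: none
Why: Negishi sp2–sp3 coupling; a bulky electron-rich phosphine is used for oxidative addition into the hindered triflate, and the alkylzinc transfers C9–C8 without disturbing the alkene position.

Step 8
Reactants: 10 2-{[(3R,4R)-2,3-dimethyl-4-(triisopropylsilyloxy)cyclohex-1-en-1-yl]methyl}-1,3-dioxolane
Product: 11 2-[(3R,4R)-2,3-dimethyl-4-(triisopropylsilyloxy)cyclohex-1-en-1-yl]acetaldehyde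
Conditions: TESOTf, 2,4,6-collidine, CH2Cl2, 0 °C; then H2O
Reagents that add atoms: water, O
Why: Silyl triflate–collidine cleavage of an aldehyde acetal; the dioxolane opens to a collidinium adduct that water hydrolyses without free acid, so the TIPS ether survives and the β,γ-alkene is not drawn into conjugation.

Step 9
Reactants: 11 2-[(3R,4R)-2,3-dimethyl-4-(triisopropylsilyloxy)cyclohex-1-en-1-yl]acetaldehyde
Product: 12 tert-butyl({(E)-2-[(3R,4R)-2,3-dimethyl-4-(triisopropylsilyloxy)cyclohex-1-en-1-yl]ethenyl}oxy)dimethylsilane
Conditions: TBSOTf, Et3N, CH2Cl2, −78 → 0 °C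
Reagents that add atoms: tert-butyldimethylsilyl trifluoromethanesulfonate, CC(C)(C)[Si](C)(C)OS(=O)(=O)C(F)(F)F
Why: Soft enolisation; O-silylation of the aldehyde and loss of the doubly activated C9 proton give the 1-silyloxydiene. The E enol ether is expected because a Z silyloxy group would clash with C1 or C14 in any planar diene conformer.

Step 10
Reactants: 12 tert-butyl({(E)-2-[(3R,4R)-2,3-dimethyl-4-(triisopropylsilyloxy)cyclohex-1-en-1-yl]ethenyl}oxy)dimethylsilane; 13 methyl vinyl ketone
Product: 14 7α-acetyl-8α-(tert-butyldimethylsilyloxy)-4β,5β-dimethyl-3α-(triisopropylsilyloxy)-Δ9(10)-octalin (eremophilane numbering)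
Conditions: 13 (3 equiv), Me2AlCl (0.5 equiv), CH2Cl2, −78 → −40 °C; aq. NaHCO3
Reagents that add atoms: none
Why: Me2AlCl activates the enone; C5, the vinylogous donor terminus of the silyl dienol ether, bonds to the enone β-carbon C6, and C7 of the developing aluminium enolate closes onto the silyl oxocarbenium carbon C8, either in one asynchronous event or as a Mukaiyama–Michael addition followed by aldol-type closure. The closest known reaction type is the Lewis acid promoted Diels–Alder reaction of a 1-silyloxydiene with a vinyl ketone. Ring B closes by [4+2] annulation through C5–C6 and C7–C8, and the alkene moves to C9=C10. The 1-silyloxy donor dictates the regiochemistry, so the acetyl carbon C7 bonds to C8. At C5, A(1,2) strain with C14 pushes C15 pseudoaxial on the β face, so C6 enters on the α face and C14 ends β, cis to C15, the same control that operates in alkylations of 2,3-dimethylcyclohexanone enolates. At C8 the silyloxy group ends α as a consequence of the E enol ether and suprafacial bonding, and endo orientation of the acetyl group places it α at C7. Only the C5 selectivity is needed, because C8 becomes a ketone and C7 is reset in step 14, so an exo or stepwise-derived isomer converges. The reaction needs the s-cis diene despite the inward C14, which the strong donor and the Lewis acid are meant to overcome.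

Step 11
Reactants: 14 7α-acetyl-8α-(tert-butyldimethylsilyloxy)-4β,5β-dimethyl-3α-(triisopropylsilyloxy)-Δ9(10)-octalin
Product: 15 8α-(tert-butyldimethylsilyloxy)-3α-(triisopropylsilyloxy)-7βH-eremophila-9,11-diene (isopropenyl α)
Conditions: Ph3PCH3Br, KOtBu, toluene/THF, 0 °C → rt
Reagents that add atoms: methylenetriphenylphosphorane, C=P(c1ccccc1)(c1ccccc1)c1ccccc1
Why: Wittig methylenation of a methyl ketone. The α-acetyl group is equatorial and already the stable C7 epimer, so enolisation by the ylide costs nothing, and the C8 oxygen stays silylated to exclude retro-aldol cleavage.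

Step 12
Reactants: 15 8α-(tert-butyldimethylsilyloxy)-3α-(triisopropylsilyloxy)-7βH-eremophila-9,11-diene
Product: 16 3α-(triisopropylsilyloxy)-7βH-eremophila-9,11-dien-8α-ol (isopropenyl α)
Conditions: Bu4NF, AcOH (1:1), THF, 0 °C → rt
Reagents that add atoms: none
Why: Fluoride cleaves a secondary TBS ether faster than a secondary TIPS ether. Buffered fluoride is chosen over acid because the allylic C8 position would ionise readily to a tertiary allyl cation.

Step 13
Reactants: 16 3α-(triisopropylsilyloxy)-7βH-eremophila-9,11-dien-8α-ol
Product: 17 3α-(triisopropylsilyloxy)-7βH-eremophila-9,11-dien-8-one (isopropenyl α)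
Conditions: Dess–Martin periodinane, NaHCO3, CH2Cl2, 0 °C → rt
Reagents that add atoms: none
Why: Dess–Martin oxidation of an allylic alcohol under buffered, near-neutral conditions, which keeps the β,γ-isopropenyl alkene out of conjugation.

Step 14
Reactants: 17 3α-(triisopropylsilyloxy)-7βH-eremophila-9,11-dien-8-one
Product: 19 3α-(triisopropylsilyloxy)-7αH-eremophila-9,11-dien-8-one (isopropenyl β), via lithium dienolate 18 (not isolated)
Conditions: LiN(iPr)2, THF, −78 °C; then 2,6-di-tert-butyl-4-methylphenol, THF, −78 °C; pH 7 buffer
Reagents that add atoms: none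
Why: Kinetic α'-deprotonation of the enone gives dienolate 18, which is protonated at C7, the kinetic site of an extended enolate. The pseudoaxial C14 screens the β face of C7, so the bulky phenol delivers the proton from the α face and the isopropenyl group ends β.

Step 15
Reactants: 19 3α-(triisopropylsilyloxy)-7αH-eremophila-9,11-dien-8-one
Product: 20 8-(triethylsilyloxy)-3α-(triisopropylsilyloxy)-7αH,10βH-eremophila-8,11-diene (cis-fused)
Conditions: [(Ph3P)CuH]6 (0.5 equiv), Et3SiCl, benzene/THF, rt
Reagents that add atoms: chlorotriethylsilane, CC[Si](Cl)(CC)CC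
Why: Copper hydride conjugate reduction with in situ O-silylation of the copper enolate. Hydride should reach C10 on the β face, because the α face is flanked by the axial hydrogens on C2 and C4 and β delivery leads to the cis-fused enolate in which C14 and the 7β-isopropenyl group are both equatorial on ring B. The neutral medium leaves C7 untouched and the enol ether is fixed at C8=C9.

Step 16
Reactants: 20 8-(triethylsilyloxy)-3α-(triisopropylsilyloxy)-7αH,10βH-eremophila-8,11-diene
Product: 22 9β-(triethylsilyloxy)-3α-(triisopropylsilyloxy)-7αH,10βH-eremophil-11-en-8-one, via silyloxy epoxide 21 (not isolated)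
Conditions: mCPBA (1.05 equiv), NaHCO3, CH2Cl2, −20 → 0 °C
Reagents that add atoms: 3-chloroperbenzoic acid, O=C(OO)c1cccc(Cl)c1
Why: Rubottom oxidation; the electron-rich enol ether is epoxidised much faster than the 1,1-disubstituted alkene, on the convex β face because the α face is covered by the axial C4 arm of ring A. Epoxide 21 opens with 1,4-silyl shift to the 9β-silyloxy ketone, which is also the stable equatorial C9 epimer.

Step 17
Reactants: 22 9β-(triethylsilyloxy)-3α-(triisopropylsilyloxy)-7αH,10βH-eremophil-11-en-8-one
Product: 23 3α,9β-dihydroxy-7αH,10βH-eremophil-11-en-8-one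
Conditions: HF (48 % aq.), MeCN, 0 °C → rt
Reagents that add atoms: none
Why: Acidic fluoride removes both silyl ethers without base, so the α-ketol does not rearrange and the isopropenyl ketone does not conjugate; any ketol already desilylated in step 16 converges here.

Step 18
Reactants: 23 3α,9β-dihydroxy-7αH,10βH-eremophil-11-en-8-one; 24 angelic acid [(Z)-2-methylbut-2-enoic acid]
Product: 26 (3R,4R,5R,7R,9R,10S)-3α,9β-bis(angeloyloxy)-7αH,10βH-eremophil-11-en-8-one (target), via mixed anhydride 25 (not isolated)
Conditions: 24 (3 equiv), 2,4,6-trichlorobenzoyl chloride, Et3N, toluene, rt; then 23, toluene, 75 °C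
Reagents that add atoms: none
Why: Yamaguchi-type esterification; the hydroxyls attack the unhindered angeloyl carbonyl of anhydride 25. Omitting a nucleophilic acyl-transfer catalyst suppresses the addition–elimination path that turns angelate into tiglate, and C7 and C9 are at their stable configurations so warming cannot epimerise them.

## Compound list

1 | 1,4-dioxaspiro[4.5]dec-6-en-8-one | O=C1C=CC2(CC1)OCCO2 | starting material
2 | (R)-1,4-dioxaspiro[4.5]dec-6-en-8-ol | O[C@H]1C=CC2(CC1)OCCO2 | intermediate
3 | (R)-8-(triisopropylsilyloxy)-1,4-dioxaspiro[4.5]dec-6-ene | CC(C)[Si](O[C@H]1C=CC2(CC1)OCCO2)(C(C)C)C(C)C | intermediate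
4 | (R)-4-(triisopropylsilyloxy)cyclohex-2-en-1-one | O=C1CC[C@@H](O[Si](C(C)C)(C(C)C)C(C)C)C=C1 | intermediate
5 | (R)-2-iodo-4-(triisopropylsilyloxy)cyclohex-2-en-1-one | O=C1CC[C@@H](O[Si](C(C)C)(C(C)C)C(C)C)C=C1I | intermediate
6 | (R)-2-methyl-4-(triisopropylsilyloxy)cyclohex-2-en-1-one | O=C1CC[C@@H](O[Si](C(C)C)(C(C)C)C(C)C)C=C1C | intermediate
7 | lithium (3R,4R)-2,3-dimethyl-4-(triisopropylsilyloxy)cyclohex-1-en-1-olate | CC1=C(O[Li])CC[C@@H](O[Si](C(C)C)(C(C)C)C(C)C)[C@@H]1C | intermediate
8 | (3R,4R)-2,3-dimethyl-4-(triisopropylsilyloxy)cyclohex-1-en-1-yl trifluoromethanesulfonate | CC1=C(OS(=O)(=O)C(F)(F)F)CC[C@@H](O[Si](C(C)C)(C(C)C)C(C)C)[C@@H]1C | intermediate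
9 | (1,3-dioxolan-2-ylmethyl)zinc bromide | Br[Zn]CC1OCCO1 | starting material
10 | 2-{[(3R,4R)-2,3-dimethyl-4-(triisopropylsilyloxy)cyclohex-1-en-1-yl]methyl}-1,3-dioxolane | CC1=C(CC2OCCO2)CC[C@@H](O[Si](C(C)C)(C(C)C)C(C)C)[C@@H]1C | intermediate
11 | 2-[(3R,4R)-2,3-dimethyl-4-(triisopropylsilyloxy)cyclohex-1-en-1-yl]acetaldehyde | CC1=C(CC=O)CC[C@@H](O[Si](C(C)C)(C(C)C)C(C)C)[C@@H]1C | intermediate
12 | tert-butyl({(E)-2-[(3R,4R)-2,3-dimethyl-4-(triisopropylsilyloxy)cyclohex-1-en-1-yl]ethenyl}oxy)dimethylsilane | CC1=C(/C=C/O[Si](C)(C)C(C)(C)C)CC[C@@H](O[Si](C(C)C)(C(C)C)C(C)C)[C@@H]1C | intermediate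
13 | methyl vinyl ketone (but-3-en-2-one) | CC(=O)C=C | starting material
14 | 7α-acetyl-8α-(tert-butyldimethylsilyloxy)-4β,5β-dimethyl-3α-(triisopropylsilyloxy)-Δ9(10)-octalin | CC(=O)[C@@H]1C[C@@]2(C)C(=C[C@@H]1O[Si](C)(C)C(C)(C)C)CC[C@@H](O[Si](C(C)C)(C(C)C)C(C)C)[C@@H]2C | intermediate
15 | 8α-(tert-butyldimethylsilyloxy)-3α-(triisopropylsilyloxy)-7βH-eremophila-9,11-diene | C=C(C)[C@@H]1C[C@@]2(C)C(=C[C@@H]1O[Si](C)(C)C(C)(C)C)CC[C@@H](O[Si](C(C)C)(C(C)C)C(C)C)[C@@H]2C | intermediate
16 | 3α-(triisopropylsilyloxy)-7βH-eremophila-9,11-dien-8α-ol | C=C(C)[C@@H]1C[C@@]2(C)C(=C[C@@H]1O)CC[C@@H](O[Si](C(C)C)(C(C)C)C(C)C)[C@@H]2C | intermediate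
17 | 3α-(triisopropylsilyloxy)-7βH-eremophila-9,11-dien-8-one | C=C(C)[C@@H]1C[C@@]2(C)C(=CC1=O)CC[C@@H](O[Si](C(C)C)(C(C)C)C(C)C)[C@@H]2C | intermediate
18 | lithium 3α-(triisopropylsilyloxy)eremophila-7,9,11-trien-8-olate | C=C(C)C=1C[C@@]2(C)C(=CC=1O[Li])CC[C@@H](O[Si](C(C)C)(C(C)C)C(C)C)[C@@H]2C | intermediate
19 | 3α-(triisopropylsilyloxy)-7αH-eremophila-9,11-dien-8-one | C=C(C)[C@H]1C[C@@]2(C)C(=CC1=O)CC[C@@H](O[Si](C(C)C)(C(C)C)C(C)C)[C@@H]2C | intermediate
20 | 8-(triethylsilyloxy)-3α-(triisopropylsilyloxy)-7αH,10βH-eremophila-8,11-diene | C=C(C)[C@H]1C[C@@]2(C)[C@H](CC[C@@H](O[Si](C(C)C)(C(C)C)C(C)C)[C@@H]2C)C=C1O[Si](CC)(CC)CC | intermediate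
21 | 8β,9β-epoxy-8α-(triethylsilyloxy)-3α-(triisopropylsilyloxy)-7αH,10βH-eremophil-11-ene | C=C(C)[C@H]1C[C@@]2(C)[C@H](CC[C@@H](O[Si](C(C)C)(C(C)C)C(C)C)[C@@H]2C)[C@H]3O[C@@]13O[Si](CC)(CC)CC | intermediate
22 | 9β-(triethylsilyloxy)-3α-(triisopropylsilyloxy)-7αH,10βH-eremophil-11-en-8-one | C=C(C)[C@H]1C[C@@]2(C)[C@H](CC[C@@H](O[Si](C(C)C)(C(C)C)C(C)C)[C@@H]2C)[C@@H](O[Si](CC)(CC)CC)C1=O | intermediate
23 | 3α,9β-dihydroxy-7αH,10βH-eremophil-11-en-8-one | C=C(C)[C@H]1C[C@@]2(C)[C@H](CC[C@@H](O)[C@@H]2C)[C@@H](O)C1=O | intermediate
24 | angelic acid [(Z)-2-methylbut-2-enoic acid] | C/C=C(/C)C(=O)O | starting material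
25 | angelic 2,4,6-trichlorobenzoic anhydride | C/C=C(/C)C(=O)OC(=O)c1c(Cl)cc(Cl)cc1Cl | intermediate
26 | (3R,4R,5R,7R,9R,10S)-3α,9β-bis(angeloyloxy)-7αH,10βH-eremophil-11-en-8-one | C=C(C)[C@H]1C[C@@]2(C)[C@H](CC[C@@H](OC(=O)/C(C)=C\C)[C@@H]2C)[C@@H](OC(=O)/C(C)=C\C)C1=O | target

## Step count and least certain steps

Total step count: 18. Longest linear sequence: 18 steps (1 to 26); 9, 13 and 24 enter as purchased.

**Step 10 (key step).** The most likely failure is slow first bond formation at the fully substituted C5, whose methyl points into the diene. Protodesilylation of the dienol ether, polymerisation of the enone or arrest at the open-chain Michael stage could then overtake ring closure. A second risk is erosion of facial selectivity at C5 if the ring A conformer with equatorial C15 reacts, or if the axial C3 silyloxy group hinders the α face.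

Fallback: set out from 12 and heat it with but-3-yn-2-one in toluene. The linear alkynone is a slimmer and more reactive dienophile, and it should give the cyclohexadiene F1, which cannot aromatise or eliminate because C5 is quaternary and C8 has no sp3 neighbour bearing hydrogen. Conjugate reduction of the C6=C7 enone of F1 with [(Ph3P)CuH]6 in wet benzene and protonation at C7 returns to the route at 14; either C7 epimer is acceptable.

**Step 14.** Facial discrimination in the protonation may be poor because a proton is small. Protonation at the terminal carbon of the extended enolate may compete and conjugate the alkene, and the less stable 7β enone may revert during work-up.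

Fallback: set out from 17 and postpone the inversion. Copper hydride reduction with Et3SiCl as in step 15 should give the 7-epimeric enol ether F2, and peracid oxidation as in step 16 the 7-epimeric silyloxy ketone F3. In this cis-fused ketone the α-isopropenyl group is forced axial against the C4 arm, so brief equilibration with a catalytic amidine base in toluene should move C7 to the equatorial β position and come back to the route at 22. The equilibration is stopped before γ-reprotonation conjugates the alkene.

**Step 15.** Hydride transfer to a β,β-disubstituted enone next to a quaternary carbon may be slow. Carbonyl reduction may compete, or delivery to the α face may give the trans fusion.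

**Step 12.** Discrimination between the hindered allylic TBS ether and the TIPS ether may be incomplete, with loss of the C3 protecting group or slow reaction.

Fallback: set out from 15 and remove both silyl groups with excess Bu4NF in warm THF to give the diol F4. Oxidise only the allylic C8 carbinol with MnO2 in CH2Cl2 to the hydroxy enone F5, then re-silylate C3 with TIPSOTf/2,6-lutidine to come back to the route at 17.

**Step 18.** Geometric isomerisation of the angeloyl group to tiglate during acyl transfer is the main risk, together with incomplete acylation of the two hindered hydroxyls.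

Fallback: set out from 23 and build the Z alkene on the ester. Acylate both hydroxyls with 2-[bis(2,2,2-trifluoroethoxy)phosphoryl]propanoic acid (carbodiimide, DMAP) to give the bis-phosphonate F6. Still–Gennari olefination with acetaldehyde (KN(SiMe3)2, 18-crown-6, THF, −78 °C, base limited to the phosphonate stoichiometry) then forms both Z-2-methylbut-2-enoates and arrives at 26.

## Further compounds

F1 | step 10 | 7-acetyl-8α-(tert-butyldimethylsilyloxy)-4β,5β-dimethyl-3α-(triisopropylsilyloxy)-Δ6,Δ9(10)-hexalin | CC(=O)C1=C[C@@]2(C)C(=C[C@@H]1O[Si](C)(C)C(C)(C)C)CC[C@@H](O[Si](C(C)C)(C(C)C)C(C)C)[C@@H]2C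
F2 | step 14 | 8-(triethylsilyloxy)-3α-(triisopropylsilyloxy)-7βH,10βH-eremophila-8,11-diene | C=C(C)[C@@H]1C[C@@]2(C)[C@H](CC[C@@H](O[Si](C(C)C)(C(C)C)C(C)C)[C@@H]2C)C=C1O[Si](CC)(CC)CC
F3 | step 14 | 9β-(triethylsilyloxy)-3α-(triisopropylsilyloxy)-7βH,10βH-eremophil-11-en-8-one | C=C(C)[C@@H]1C[C@@]2(C)[C@H](CC[C@@H](O[Si](C(C)C)(C(C)C)C(C)C)[C@@H]2C)[C@@H](O[Si](CC)(CC)CC)C1=O
F4 | step 12 | 7βH-eremophila-9,11-diene-3α,8α-diol | C=C(C)[C@@H]1C[C@@]2(C)C(=C[C@@H]1O)CC[C@@H](O)[C@@H]2C
F5 | step 12 | 3α-hydroxy-7βH-eremophila-9,11-dien-8-one | C=C(C)[C@@H]1C[C@@]2(C)C(=CC1=O)CC[C@@H](O)[C@@H]2C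
F6 | step 18 | 3α,9β-bis{2-[bis(2,2,2-trifluoroethoxy)phosphoryl]propanoyloxy}-7αH,10βH-eremophil-11-en-8-one | C=C(C)[C@H]1C[C@@]2(C)[C@H](CC[C@@H](OC(=O)C(C)P(=O)(OCC(F)(F)F)OCC(F)(F)F)[C@@H]2C)[C@@H](OC(=O)C(C)P(=O)(OCC(F)(F)F)OCC(F)(F)F)C1=O
A1 | alternative 1 | 2-(but-3-en-1-yl)-2-methyl-3-vinylcyclohexan-1-one (vinyl cis to butenyl) | C=CCC[C@@]1(C)[C@H](CCCC1=O)C=C
A2 | alternative 1 | 2-(but-3-en-1-yl)cyclohex-2-en-1-one | C=CCCC1=CCCCC1=O
A3 | alternative 2 | cis-fused octalin with C5 methyl, C4 ketone, C3 PMB ether and C8=C9 enol TBS ether | C1C[C@@]2(C)[C@H](CC[C@@H](OCc3ccc(OC)cc3)C2=O)C=C1O[Si](C)(C)C(C)(C)C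
A4 | alternative 2 | (Z)-trienone with methacryloyl unit, C3 PMB ether and 2-(TBS-oxy)diene | C=C(C)C(=O)[C@H](OCc1ccc(OC)cc1)CC/C=C\C(=C)O[Si](C)(C)C(C)(C)C
A5 | alternative 3 | cis-fused octalin C9 carbinol with C1=C2 alkene, C8 TES ether and C3 TBS ether | [C@@H]1(O[Si](CC)(CC)CC)CC[C@@]2(C)[C@H](C=C[C@@H](O[Si](C)(C)C(C)(C)C)[C@@H]2C)[C@H]1O
A6 | alternative 3 | ring A allylsilane (C2 trimethylsilyl, C3 TBS ether, C4 and C5 methyls) with 2-(triethylsilyloxy)-4-butanal chain on C5 | O=C[C@H](O[Si](CC)(CC)CC)CC[C@@]1(C)C=C[C@H]([Si](C)(C)C)[C@@H](O[Si](C)(C)C(C)(C)C)[C@@H]1C
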